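In a one-step world, every bit of starting material lost is product, so one constant gives the yield of the tanks and of the closed flask alike. Take that world as the zero of your scale.

| setting | north-west | north | west | eta | zeta | beta |
|---|---|---|---|---|---|---|
| starting material | 20 mM | 10 mM | 15 mM | 20 mM | 20 mM | 20 mM |
| remark | run made earlier | run made earlier | run made earlier | a single well-mixed tank run continuously and read at steady state, 75.0 h in it on average | one stirred flow tank at steady state, fed with the mixture as stated, mean residence time 25 h | a closed flask charged with all of it at once and left for 25 h |
| time |  |  |  |  |  | 25 h |

| run | time / h | product / % | starting material / % |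
|---|---|---|---|
| north-west | 6.00 | 2.0 | 65.5 |
| north-west | 12.0 | 8.8 | 44.6 |
| north-west | 20.0 | 23.0 | 25.1 |
| north-west | 25.0 | 32.3 | 18.2 |
| north | 8.00 | 4.1 | 57.5 |
| north | 15.0 | 13.7 | 36.0 |
| north | 25.0 | 32.2 | 18.5 |
| north | 30.0 | 39.8 | 12.5 |
| west | 4.00 | 1.1 | 76.7 |
| west | 10.0 | 6.8 | 50.2 |
| west | 20.0 | 22.7 | 25.3 |
| west | 30.0 | 40.5 | 12.4 |

(each reading ± 0.5 percentage points)

- the set-up with the highest amount of product at the outlet or at the end, in percent of the starting material put in ("none" if the first two lie within 2 percentage points) (eta / zeta / beta / none)
- amount of product at the outlet or at the end, in percent of the starting material put in, eta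
- amount of product at the outlet or at the end, in percent of the starting material put in, zeta
- amount of product at the outlet or at the end, in percent of the starting material put in, beta

- the stated concentrations are those of everything mixed, before any reaction; amounts are the same in each set-up
- the analysis behind the earlier runs scatters by 0.5 percentage points, standard deviation
- the earlier runs were made in a closed, stirred flask

The north and north-west runs, charged at 10 mM and 20 mM, read 32.2 % and 32.3 % product at 25.0 h, so in these two runs the percentage at that time does not follow the charge. The north-west starting material at that time gives the one-step constant k, the rate constant of a single first-order loss: 0.0681 h⁻¹. A steady tank with mean residence time τ then has the one-step ceiling kτ/(1+kτ) on product: 63.0 % for zeta and 83.6 % for eta.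

Product trails the loss. Of the starting material consumed, the north-west run shows a share 0.395 as product at 25.0 h, and the north run 0.455 at 30.0 h. My reckoning puts zeta near 24.9 % and beta at the 32.3 % read, with eta at 33.0 % if the share stays at the north-west value, and higher if it goes on rising as the later north reading suggests. I expect eta best, because its mean residence time is longer than beta's time.

The forecast gave 60 % for eta, 28.5 % for zeta and 32.3 % for beta: “Eta wins easily because of its threefold longer residence time.”

The flask gives 53.7 % for eta, 27.0 % for zeta and 32.1 % for beta, so eta is best.

    starting material → intermediate B (k = 0.0120 h⁻¹)
    intermediate B ⇌ intermediate C (K = 0.140, k = 0.0620 h⁻¹)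
    intermediate A → intermediate D (k = 0.260 h⁻¹)
    starting material → intermediate A (k = 0.0570 h⁻¹)
    intermediate D → product (k = 0.0590 h⁻¹)

Eta's product stands below its ceiling. Its tank holds 3.24 mM starting material, and k reckons 3.27 mM. Beta left for 250 h has a one-step value from k of >99.9 %, and it holds 82.6 % product.

The readings were generated by integration on assumed constants; noise was put on by code.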